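The route rests on cutting ring C of the flavanone away from ring A at two bonds, O-1–C-8a and C-4–C-4a, which sit on adjacent carbons of the phloroglucinol ring and so map onto an aryne. In the key step fluoride unmasks, in one flask, a secondary alkoxide from an enantiopure β-silyloxy ester and 3,5-bis(benzyloxy)benzyne; O-arylation and acyl capture of the resulting aryl anion build the chroman-4-one with the preset (S)-C-2 untouched, the 5-oxygen steering the regiochemistry. The precursor is an open-chain methyl 3-aryl-3-(triethylsilyloxy)propanoate whose aryl group already carries the protected luteolin unit through the 2′–8″ biaryl bond, made by Suzuki coupling.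

Key step: step 11

Assumption: the target structure fixes only C-2 of the flavanone as (S); the hindered 2′–8″ biaryl axis is not defined, so it is left uncontrolled and the biaryl compounds (13, 22, 24, 25, 26) may exist as two rotamers about it.

**Step 1**
Reactants: 1 luteolin
Product: 2 5,7,3′,4′-tetra-O-benzylluteolin
Conditions: BnBr (6 equiv), K2CO3, DMF, 80 °C
Reagents that add atoms: benzyl bromide, BrCc1ccccc1
Why: Williamson ether synthesis of all four phenols, the excess of benzyl bromide and heat being needed for the hydrogen-bonded 5-OH.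

**Step 2**
Reactants: 2 5,7,3′,4′-tetra-O-benzylluteolin
Product: 3 8-iodo-5,7,3′,4′-tetra-O-benzylluteolin
Conditions: NIS, TFA (cat.), CH2Cl2, 0 °C to rt, dark
Reagents that add atoms: N-iodosuccinimide, O=C1CCC(=O)N1I
Why: Electrophilic aromatic iodination, which in 5,7-dialkoxyflavones is expected at C-8 (ortho to the 7-oxygen and to O-1, para to the 5-oxygen, less hindered than C-6), while ring B is deactivated by the pyranone.

**Step 3**
Reactants: 4 2-bromo-3-hydroxy-4-methoxybenzaldehyde
Product: 6 2-bromo-3,4-dihydroxybenzaldehyde, via cyclic bromoborate 5 (not isolated)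
Conditions: BBr3, CH2Cl2, −78 °C to rt; then H2O
Reagents that add atoms: none
Why: Lewis acid cleavage of the aryl methyl ether by BBr3, assisted by the neighbouring phenol through borate 5, which aqueous work-up hydrolyses, while aldehyde and aryl bromide are not touched.

**Step 4**
Reactants: 6 2-bromo-3,4-dihydroxybenzaldehyde
Product: 7 3,4-bis(benzyloxy)-2-bromobenzaldehyde
Conditions: BnBr, K2CO3, DMF, 60 °C
Reagents that add atoms: benzyl bromide, BrCc1ccccc1
Why: Williamson ether synthesis of both phenols, so that all eight hydroxyl groups of the target end up under the same hydrogenolysable group.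

**Step 5**
Reactants: 7 3,4-bis(benzyloxy)-2-bromobenzaldehyde; 8 1-(tert-butyldimethylsilyloxy)-1-methoxyethene
Product: 10 methyl (S)-3-[3,4-bis(benzyloxy)-2-bromophenyl]-3-hydroxypropanoate, via trichlorosilyl ether 9 (not isolated)
Conditions: SiCl4, chiral 1,1′-binaphthyl-2,2′-diamine-derived bisphosphoramide (5 mol %, the enantiomer that directs Si-face attack), iPr2NEt (cat.), CH2Cl2, −78 °C; then aq. NaHCO3
Reagents that add atoms: none
Why: Catalytic asymmetric Mukaiyama aldol addition under Lewis base activation of SiCl4, in which the enantiomer of the bisphosphoramide that shields the Re face of the bound aldehyde is used so that the ketene acetal adds to the Si face and sets C-3 as (S), and hydrolysis of 9 on work-up gives the free alcohol.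

**Step 6**
Reactants: 10 methyl (S)-3-[3,4-bis(benzyloxy)-2-bromophenyl]-3-hydroxypropanoate
Product: 11 methyl (S)-3-[3,4-bis(benzyloxy)-2-bromophenyl]-3-(triethylsilyloxy)propanoate
Conditions: TESCl, imidazole, DMF, 0 °C to rt
Reagents that add atoms: chlorotriethylsilane, CC[Si](Cl)(CC)CC
Why: Silylation of the secondary alcohol, giving an ether that should survive the basic coupling of step 7 but is cleaved by fluoride in step 11.

**Step 7**
Reactants: 3 8-iodo-5,7,3′,4′-tetra-O-benzylluteolin; 11 methyl (S)-3-[3,4-bis(benzyloxy)-2-bromophenyl]-3-(triethylsilyloxy)propanoate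
Product: 13 methyl (S)-3-[3,4-bis(benzyloxy)-2-(5,7,3′,4′-tetra-O-benzylluteolin-8-yl)phenyl]-3-(triethylsilyloxy)propanoate, via pinacol boronate 12 (not isolated)
Conditions: 3 (1.3 equiv), HBpin, Et3N, Pd(OAc)2, SPhos, dioxane, 80 °C; then 11, K3PO4, H2O, 100 °C
Reagents that add atoms: none
Why: One-pot Miyaura-type borylation of the iodide with pinacolborane followed by Suzuki–Miyaura coupling, in which the bulky electron-rich SPhos ligand supports transmetalation and reductive elimination at the tetra-ortho-substituted biaryl bond while K3PO4 leaves the ester, the silyl ether and the stereocenter alone.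

**Step 8**
Reactants: 14 3,5-bis(benzyloxy)phenol
Product: 15 3,5-bis(benzyloxy)phenyl N-isopropylcarbamate
Conditions: iPrNCO, Et3N (cat.), CH2Cl2, rt
Reagents that add atoms: isopropyl isocyanate, CC(C)N=C=O
Why: Addition of the phenol to the isocyanate gives an N-H carbamate, a strong ortho-directing group that can be removed later under mild base.

**Step 9**
Reactants: 15 3,5-bis(benzyloxy)phenyl N-isopropylcarbamate
Product: 19 3,5-bis(benzyloxy)-2-(trimethylsilyl)phenyl N-isopropylcarbamate, via N-silyl carbamate 16 (not isolated), via aryllithium 17 (not isolated), via N-silyl arylsilane 18 (not isolated)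
Conditions: TBSOTf, TMEDA, Et2O, 0 °C to rt; n-BuLi, TMEDA, −78 °C; TMSCl, −78 °C to rt; aq. NaHSO4
Reagents that add atoms: chlorotrimethylsilane, C[Si](C)(C)Cl
Why: Directed ortho-metalation, in which the N-silylated carbamate and the neighbouring benzyloxy group together direct n-BuLi to C-2 at −78 °C (faster than benzylic deprotonation), TMSCl traps aryllithium 17 and acidic work-up removes the N-silyl group.

**Step 10**
Reactants: 19 3,5-bis(benzyloxy)-2-(trimethylsilyl)phenyl N-isopropylcarbamate
Product: 21 3,5-bis(benzyloxy)-2-(trimethylsilyl)phenyl trifluoromethanesulfonate, via silyl phenol 20 (not isolated)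
Conditions: Et2NH, DBU, MeCN, 40 °C; then PhNTf2, rt
Reagents that add atoms: N-phenylbis(trifluoromethanesulfonimide), O=S(=O)(N(c1ccccc1)S(=O)(=O)C(F)(F)F)C(F)(F)F
Why: DBU cleaves the N-H carbamate by E1cB elimination (Et2NH traps the isocyanate) and the phenoxide of 20 is triflated in the same flask, giving the 2-silylaryl triflate aryne precursor.

**Step 11**
Reactants: 13 methyl (S)-3-[3,4-bis(benzyloxy)-2-(5,7,3′,4′-tetra-O-benzylluteolin-8-yl)phenyl]-3-(triethylsilyloxy)propanoate; 21 3,5-bis(benzyloxy)-2-(trimethylsilyl)phenyl trifluoromethanesulfonate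
Product: 25 (2S)-5,7,3′,4′-tetra-O-benzyl-2′-(5,7,3′,4′-tetra-O-benzylluteolin-8-yl)eriodictyol (octabenzyl ether of the target), via cesium alkoxide 22 (not isolated), via 3,5-bis(benzyloxy)benzyne 23 (not isolated), via aryl anion 24 (not isolated)
Conditions: CsF, 18-crown-6, THF, −20 °C to rt, 21 (1.5 equiv) added over 3 h; pH 7 buffer quench
Reagents that add atoms: none
Why: Proposed new method: fluoride cleaves the O–Si bond of 13 to alkoxide 22 and triggers 1,2-elimination of 21 to aryne 23; the alkoxide oxygen adds to the aryne carbon remote from the flanking benzyloxy group, and aryl anion 24, which sits ortho to the new ether, attacks the methyl ester and expels methoxide, so that the O-1–C-8a and C-4–C-4a bonds form in one operation. The closest known reaction type is the fluoride-induced annulation of arynes with salicylate esters to xanthones (related to the aryne insertion into the C–O bond of carboxylic acids that leads to chroman-4-ones); new is the use of an aliphatic β-alkoxide ester as the O,C-1,4 partner. Ring C closes as a formal [4+2] annulation whose last bond forms by 6-exo-trig addition–elimination of the aryl anion at the ester carbonyl. No stereocenter is formed: C-2 comes from step 5 and none of its bonds is broken, so (S) is retained. The step needs O-attack at one carbon of the unsymmetrical aryne, which the 3-benzyloxy group secures by its inductive and distortion effect (the anion develops next to it, giving the 5,7-pattern), and acyl capture ahead of protonation, which the six-membered transition state in an aprotic medium favours. A modest excess of 21 consumes liberated methoxide and a prompt buffered quench limits retro-oxa-Michael opening of ring C.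

**Step 12**
Reactants: 25 (2S)-5,7,3′,4′-tetra-O-benzyl-2′-(5,7,3′,4′-tetra-O-benzylluteolin-8-yl)eriodictyol
Product: 26 (2S)-2′-(luteolin-8-yl)eriodictyol (the target)
Conditions: H2 (1 atm), Pd(OH)2/C, THF–MeOH, rt
Reagents that add atoms: none
Why: Catalytic hydrogenolysis of the eight benzyl ethers under neutral conditions, which should leave the flavone double bond, both carbonyl groups and the base-sensitive stereocenter C-2 untouched.

**Compound list**

1 | luteolin | O=c1cc(-c2ccc(O)c(O)c2)oc2cc(O)cc(O)c12 | starting material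
2 | 5,7,3′,4′-tetra-O-benzylluteolin | O=c1cc(-c2ccc(OCc3ccccc3)c(OCc3ccccc3)c2)oc2cc(OCc3ccccc3)cc(OCc3ccccc3)c12 | intermediate
3 | 8-iodo-5,7,3′,4′-tetra-O-benzylluteolin | O=c1cc(-c2ccc(OCc3ccccc3)c(OCc3ccccc3)c2)oc2c(I)c(OCc3ccccc3)cc(OCc3ccccc3)c12 | intermediate
4 | 2-bromo-3-hydroxy-4-methoxybenzaldehyde | COc1ccc(C=O)c(Br)c1O | starting material
5 | 2,4-dibromo-1,3,2-benzodioxaborole-5-carbaldehyde (cyclic bromoborate of 6) | O=Cc1ccc2OB(Br)Oc2c1Br | intermediate
6 | 2-bromo-3,4-dihydroxybenzaldehyde | O=Cc1ccc(O)c(O)c1Br | intermediate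
7 | 3,4-bis(benzyloxy)-2-bromobenzaldehyde | O=Cc1ccc(OCc2ccccc2)c(OCc2ccccc2)c1Br | intermediate
8 | 1-(tert-butyldimethylsilyloxy)-1-methoxyethene | C=C(OC)O[Si](C)(C)C(C)(C)C | starting material
9 | methyl (S)-3-[3,4-bis(benzyloxy)-2-bromophenyl]-3-(trichlorosilyloxy)propanoate | COC(=O)C[C@@H](c1ccc(OCc2ccccc2)c(OCc2ccccc2)c1Br)O[Si](Cl)(Cl)Cl | intermediate
10 | methyl (S)-3-[3,4-bis(benzyloxy)-2-bromophenyl]-3-hydroxypropanoate | COC(=O)C[C@@H](c1ccc(OCc2ccccc2)c(OCc2ccccc2)c1Br)O | intermediate
11 | methyl (S)-3-[3,4-bis(benzyloxy)-2-bromophenyl]-3-(triethylsilyloxy)propanoate | COC(=O)C[C@@H](c1ccc(OCc2ccccc2)c(OCc2ccccc2)c1Br)O[Si](CC)(CC)CC | intermediate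
12 | 5,7,3′,4′-tetra-O-benzylluteolin-8-boronic acid pinacol ester | O=c1cc(-c2ccc(OCc3ccccc3)c(OCc3ccccc3)c2)oc2c(B3OC(C)(C)C(C)(C)O3)c(OCc3ccccc3)cc(OCc3ccccc3)c12 | intermediate
13 | methyl (S)-3-[3,4-bis(benzyloxy)-2-(5,7,3′,4′-tetra-O-benzylluteolin-8-yl)phenyl]-3-(triethylsilyloxy)propanoate | COC(=O)C[C@@H](c1ccc(OCc2ccccc2)c(OCc2ccccc2)c1-c1c(OCc2ccccc2)cc(OCc2ccccc2)c2c(=O)cc(-c3ccc(OCc4ccccc4)c(OCc4ccccc4)c3)oc12)O[Si](CC)(CC)CC | intermediate
14 | 3,5-bis(benzyloxy)phenol | Oc1cc(OCc2ccccc2)cc(OCc2ccccc2)c1 | starting material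
15 | 3,5-bis(benzyloxy)phenyl N-isopropylcarbamate | CC(C)NC(=O)Oc1cc(OCc2ccccc2)cc(OCc2ccccc2)c1 | intermediate
16 | 3,5-bis(benzyloxy)phenyl N-(tert-butyldimethylsilyl)-N-isopropylcarbamate | CC(C)N(C(=O)Oc1cc(OCc2ccccc2)cc(OCc2ccccc2)c1)[Si](C)(C)C(C)(C)C | intermediate
17 | 2-lithio derivative of 16 (lithium between the carbamate oxygen and a benzyloxy group) | CC(C)N(C(=O)Oc1cc(OCc2ccccc2)cc(OCc2ccccc2)c1[Li])[Si](C)(C)C(C)(C)C | intermediate
18 | 3,5-bis(benzyloxy)-2-(trimethylsilyl)phenyl N-(tert-butyldimethylsilyl)-N-isopropylcarbamate | CC(C)N(C(=O)Oc1cc(OCc2ccccc2)cc(OCc2ccccc2)c1[Si](C)(C)C)[Si](C)(C)C(C)(C)C | intermediate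
19 | 3,5-bis(benzyloxy)-2-(trimethylsilyl)phenyl N-isopropylcarbamate | CC(C)NC(=O)Oc1cc(OCc2ccccc2)cc(OCc2ccccc2)c1[Si](C)(C)C | intermediate
20 | 3,5-bis(benzyloxy)-2-(trimethylsilyl)phenol | Oc1cc(OCc2ccccc2)cc(OCc2ccccc2)c1[Si](C)(C)C | intermediate
21 | 3,5-bis(benzyloxy)-2-(trimethylsilyl)phenyl trifluoromethanesulfonate | O=S(=O)(Oc1cc(OCc2ccccc2)cc(OCc2ccccc2)c1[Si](C)(C)C)C(F)(F)F | intermediate
22 | cesium alkoxide of desilylated 13 | COC(=O)C[C@@H](c1ccc(OCc2ccccc2)c(OCc2ccccc2)c1-c1c(OCc2ccccc2)cc(OCc2ccccc2)c2c(=O)cc(-c3ccc(OCc4ccccc4)c(OCc4ccccc4)c3)oc12)[O-].[Cs+] | intermediate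
23 | 3,5-bis(benzyloxy)benzyne | C1#CC(OCc2ccccc2)=CC(OCc2ccccc2)=C1 | intermediate
24 | cesium aryl anion from O-arylation of 22 by 23 (anion between the ether carbon and a benzyloxy carbon) | COC(=O)C[C@@H](c1ccc(OCc2ccccc2)c(OCc2ccccc2)c1-c1c(OCc2ccccc2)cc(OCc2ccccc2)c2c(=O)cc(-c3ccc(OCc4ccccc4)c(OCc4ccccc4)c3)oc12)Oc1cc(OCc2ccccc2)cc(OCc2ccccc2)[c-]1.[Cs+] | intermediate
25 | (2S)-5,7,3′,4′-tetra-O-benzyl-2′-(5,7,3′,4′-tetra-O-benzylluteolin-8-yl)eriodictyol | O=C1C[C@@H](c2ccc(OCc3ccccc3)c(OCc3ccccc3)c2-c2c(OCc3ccccc3)cc(OCc3ccccc3)c3c(=O)cc(-c4ccc(OCc5ccccc5)c(OCc5ccccc5)c4)oc23)Oc2cc(OCc3ccccc3)cc(OCc3ccccc3)c21 | intermediate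
26 | (2S)-2′-(luteolin-8-yl)eriodictyol | O=C1C[C@@H](c2ccc(O)c(O)c2-c2c(O)cc(O)c3c(=O)cc(-c4ccc(O)c(O)c4)oc23)Oc2cc(O)cc(O)c21 | target

Total step count: 12. Longest linear sequence: 7 steps (steps 3, 4, 5, 6, 7, 11, 12, from compound 4).

**Steps most likely to fail**

1. Step 11 (Proposed new method). Desilylation may lag behind aryne formation, so that the aryne is lost to self-reaction. The free alkoxide may fragment by retro-aldol cleavage or eliminate. The aryl anion may be protonated before it reaches the ester. Liberated methoxide may open ring C and erode the configuration at C-2. The fallback uses known chemistry, sets out from 13 and comes back at 25. Bu4NF buffered with AcOH in THF removes the silyl group and should give methyl (S)-3-[3,4-bis(benzyloxy)-2-(5,7,3′,4′-tetra-O-benzylluteolin-8-yl)phenyl]-3-hydroxypropanoate F1. The neutral alcohol is then O-arylated by aryne 23, generated from 21 with CsF in MeCN (O–H insertion of an aryne, the alcohol proton quenching the aryl anion), with the same regiochemistry as in step 11, to give the 3,5-bis(benzyloxy)phenyl ether F2. LiOH in THF–H2O at 0 °C gives the carboxylic acid F3. TFAA in CH2Cl2 at 0 °C then closes ring C by intramolecular Friedel–Crafts acylation at the carbon ortho to the ether oxygen (the two ortho carbons are equivalent), which gives 25. No bond at C-2 is broken on this path and no free alkoxide or methoxide is present.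

2. Step 7. Transmetalation and reductive elimination at the tetra-ortho-substituted axis, next to the branched silyloxy side chain, may be slow enough for protodeboronation of the electron-rich boronate to win. The fallback changes the order of events, sets out from 3 and 7 and comes back at 13. The same one-pot borylation and coupling is run with the small, electron-poor bromoaldehyde 7 in place of 11 and should give the biaryl aldehyde F4. Aldol addition of 8 under the conditions of step 5 gives, through the trichlorosilyl ether F5, the hydroxy ester F1 described above, and silylation as in step 6 gives 13. On this path C-3 is set next to an existing axis, so catalyst control has to override any bias from the axis and the configuration would need to be checked.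

3. Step 5. The catalyst may discriminate poorly between the faces of the ortho-bromo, electron-rich aldehyde, giving low enantiomeric purity that is carried to the target. The fallback sets out from 7 and comes back at 10. Roskamp homologation of 7 with methyl diazoacetate (SnCl2, CH2Cl2, rt) should give the β-keto ester F6. Noyori hydrogenation (H2, RuCl2[(R)-BINAP], MeOH) reduces the ketone under chelate control by the ester and is expected to give (S)-10, the aryl bromide and benzyl ethers being inert to this catalyst.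

**Further compounds**

F1 | step 11 | methyl (S)-3-[3,4-bis(benzyloxy)-2-(5,7,3′,4′-tetra-O-benzylluteolin-8-yl)phenyl]-3-hydroxypropanoate | COC(=O)C[C@@H](c1ccc(OCc2ccccc2)c(OCc2ccccc2)c1-c1c(OCc2ccccc2)cc(OCc2ccccc2)c2c(=O)cc(-c3ccc(OCc4ccccc4)c(OCc4ccccc4)c3)oc12)O
F2 | step 11 | methyl (S)-3-[3,5-bis(benzyloxy)phenoxy]-3-[3,4-bis(benzyloxy)-2-(5,7,3′,4′-tetra-O-benzylluteolin-8-yl)phenyl]propanoate | COC(=O)C[C@@H](c1ccc(OCc2ccccc2)c(OCc2ccccc2)c1-c1c(OCc2ccccc2)cc(OCc2ccccc2)c2c(=O)cc(-c3ccc(OCc4ccccc4)c(OCc4ccccc4)c3)oc12)Oc1cc(OCc2ccccc2)cc(OCc2ccccc2)c1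
F3 | step 11 | (S)-3-[3,5-bis(benzyloxy)phenoxy]-3-[3,4-bis(benzyloxy)-2-(5,7,3′,4′-tetra-O-benzylluteolin-8-yl)phenyl]propanoic acid | OC(=O)C[C@@H](c1ccc(OCc2ccccc2)c(OCc2ccccc2)c1-c1c(OCc2ccccc2)cc(OCc2ccccc2)c2c(=O)cc(-c3ccc(OCc4ccccc4)c(OCc4ccccc4)c3)oc12)Oc1cc(OCc2ccccc2)cc(OCc2ccccc2)c1
F4 | step 7 | 3,4-bis(benzyloxy)-2-(5,7,3′,4′-tetra-O-benzylluteolin-8-yl)benzaldehyde | O=Cc1ccc(OCc2ccccc2)c(OCc2ccccc2)c1-c1c(OCc2ccccc2)cc(OCc2ccccc2)c2c(=O)cc(-c3ccc(OCc4ccccc4)c(OCc4ccccc4)c3)oc12
F5 | step 7 | methyl (S)-3-[3,4-bis(benzyloxy)-2-(5,7,3′,4′-tetra-O-benzylluteolin-8-yl)phenyl]-3-(trichlorosilyloxy)propanoate | COC(=O)C[C@@H](c1ccc(OCc2ccccc2)c(OCc2ccccc2)c1-c1c(OCc2ccccc2)cc(OCc2ccccc2)c2c(=O)cc(-c3ccc(OCc4ccccc4)c(OCc4ccccc4)c3)oc12)O[Si](Cl)(Cl)Cl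
F6 | step 5 | methyl 3-[3,4-bis(benzyloxy)-2-bromophenyl]-3-oxopropanoate | COC(=O)CC(=O)c1ccc(OCc2ccccc2)c(OCc2ccccc2)c1Br
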